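The route rests on cutting the bond between C3 of quinolinone B (the ring carbon flanked by the lactam C=O and the ether carbon C4) and C1', the methine of the second pyran (ring D) that carries the 2-hydroxy-2-methylpropyl arm. Because C1' is the sixth atom of the chain C3(B)–C4(B)–O–C4–C3–C1', a 6-exo-trig cyclisation of the C3 radical of a 3-iodo-4-alkoxyquinolinone onto an (E)-3-hydroxy-3-methylbut-1-enyl group closes ring D, sets C1' and gives the free alcohol in the last step. The precursor is a cis-3-alkenyl-4-(quinolinonyloxy) dihydropyranoquinolinone; its two stereocentres come from one dynamic-kinetic transfer hydrogenation.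

Key step: step 7

Remark: compounds 1, 4, 5 and 11 are taken as commercial; O1, C2, C3, C4 are the pyrano[3,2-c]quinoline locants of the gem-dimethyl pyran (ring C) on quinolinone A, C1' to C3' are the side-chain carbons counted outward from C3, and ring D is the pyran fused to quinolinone B.

Step 1
Reactants: 1 2-methyl-2-(trimethylsilyloxy)but-3-yne
Product: 3 (E)-1-bromo-3-methyl-3-(trimethylsilyloxy)but-1-ene, via alkenylzirconocene chloride 2 (not isolated)
Conditions: Cp2Zr(H)Cl (1.1 equiv), CH2Cl2, rt; then NBS, 0 °C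
Reagents that add atoms: N-bromosuccinimide, O=C1CCC(=O)N1Br
Why: Hydrozirconation–halogenation: Zr–H adds syn across the terminal alkyne with zirconium on the terminal carbon, and N-bromosuccinimide cleaves the C–Zr bond with retention, so the (E)-alkenyl bromide should result.

Step 2
Reactants: 4 3-acetyl-4-hydroxy-1-methylquinolin-2(1H)-one; 5 acetone
Product: 7 2,2,6-trimethyl-2,3-dihydro-4H-pyrano[3,2-c]quinoline-4,5(6H)-dione, via enone 6 (not isolated)
Conditions: acetone (excess), pyrrolidine (0.5 equiv), toluene, 4 Å sieves, reflux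
Reagents that add atoms: none
Why: Kabbe condensation: amine-mediated aldol-type condensation of the acetyl group with acetone gives enone 6, whose acidic 4-OH closes the gem-dimethyl pyranone by oxa-Michael addition, the acetyl precursor fixing the regiochemistry of ring C.

Step 3
Reactants: 7 2,2,6-trimethyl-2,3-dihydro-4H-pyrano[3,2-c]quinoline-4,5(6H)-dione; 3 (E)-1-bromo-3-methyl-3-(trimethylsilyloxy)but-1-ene
Product: 9 rac-3-[(E)-3-hydroxy-3-methylbut-1-enyl]-2,2,6-trimethyl-2,3-dihydro-4H-pyrano[3,2-c]quinoline-4,5(6H)-dione, via silyl ether 8 (not isolated)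
Conditions: LiHMDS (2.2 equiv), THF/toluene, −78 to 0 °C; Pd(P(t-Bu)3)2 (3 mol%), 3 (1.2 equiv), 0 °C to rt; then 10% aq. citric acid, THF
Reagents that add atoms: none
Why: Palladium-catalysed α-alkenylation of a ketone enolate (oxidative addition of the alkenyl bromide to zerovalent palladium, enolate transmetalation, reductive elimination) should install the whole side chain with retention of the E geometry at C3, the only enolisable carbon; C3 is formed racemic, which step 4 corrects, and the mild acid work-up frees the tertiary alcohol.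

Step 4
Reactants: 9 rac-3-[(E)-3-hydroxy-3-methylbut-1-enyl]-2,2,6-trimethyl-2,3-dihydro-4H-pyrano[3,2-c]quinoline-4,5(6H)-dione
Product: 10 (3R,4S)-4-hydroxy-3-[(E)-3-hydroxy-3-methylbut-1-enyl]-2,2,6-trimethyl-3,4-dihydro-2H-pyrano[3,2-c]quinolin-5(6H)-one
Conditions: RuCl(p-cymene)[(S,S)-TsDPEN] (2 mol%), HCO2H/Et3N (5:2), DMF, 35 °C
Reagents that add atoms: none
Why: Noyori–Ikariya asymmetric transfer hydrogenation with dynamic kinetic resolution: C3 (alpha to the ketone and allylic) racemises through the enol in the amine medium, the (S,S)-catalyst sets C4 as S by the same facial preference as for chroman-4-one, and only the enantiomer that takes hydride anti to the alkenyl group is reduced, which should give the cis (3R,4S) alcohol.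

Step 5
Reactants: 10 (3R,4S)-4-hydroxy-3-[(E)-3-hydroxy-3-methylbut-1-enyl]-2,2,6-trimethyl-3,4-dihydro-2H-pyrano[3,2-c]quinolin-5(6H)-one; 11 4-chloro-1-methylquinolin-2(1H)-one
Product: 12 (3R,4S)-3-[(E)-3-hydroxy-3-methylbut-1-enyl]-2,2,6-trimethyl-4-[(1-methyl-2-oxo-1,2-dihydroquinolin-4-yl)oxy]-3,4-dihydro-2H-pyrano[3,2-c]quinolin-5(6H)-one
Conditions: KHMDS (1.0 equiv), THF/DMF, −20 °C; then 11 (1.2 equiv), −20 °C to rt
Reagents that add atoms: none
Why: Addition–elimination (SNAr type) of the more acidic secondary benzylic alkoxide at C4 of the vinylogous carbamoyl chloride 11 forms the aryl ether without touching the C4–O bond of 10, so both stereocentres are retained; one equivalent of base at low temperature leaves the tertiary alcohol protonated and limits elimination.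

Step 6
Reactants: 12 (3R,4S)-3-[(E)-3-hydroxy-3-methylbut-1-enyl]-2,2,6-trimethyl-4-[(1-methyl-2-oxo-1,2-dihydroquinolin-4-yl)oxy]-3,4-dihydro-2H-pyrano[3,2-c]quinolin-5(6H)-one
Product: 13 (3R,4S)-3-[(E)-3-hydroxy-3-methylbut-1-enyl]-4-[(3-iodo-1-methyl-2-oxo-1,2-dihydroquinolin-4-yl)oxy]-2,2,6-trimethyl-3,4-dihydro-2H-pyrano[3,2-c]quinolin-5(6H)-one
Conditions: NIS (1.1 equiv), NaHCO3, MeCN, 0 °C to rt, dark
Reagents that add atoms: N-iodosuccinimide, O=C1CCC(=O)N1I
Why: Electrophilic iodination of a push-pull enol ether: C3 of quinolinone B is the only nucleophilic sp2 C–H position and should react far faster than the unactivated disubstituted alkene or the fully substituted quinolinone A.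

Step 7
Reactants: 13 (3R,4S)-3-[(E)-3-hydroxy-3-methylbut-1-enyl]-4-[(3-iodo-1-methyl-2-oxo-1,2-dihydroquinolin-4-yl)oxy]-2,2,6-trimethyl-3,4-dihydro-2H-pyrano[3,2-c]quinolin-5(6H)-one
Product: 14 CNP0202276.1 (the target)
Conditions: Bu3SnH (1.3 equiv, syringe pump), AIBN (0.2 equiv), benzene (0.005 M), 80 °C
Reagents that add atoms: none
Why: Iodine abstraction by the stannyl radical gives the sigma radical at C3 of quinolinone B, which adds to the proximal alkene carbon C1', and the secondary radical at C2' is then quenched by Bu3SnH; the closest known reaction type is the reductive tin-hydride cyclisation of 3-halo-4-(alkenyloxy)quinolinones and coumarins. Ring D closes in the 6-exo-trig mode, the 7-endo attack at C2' being slower. The new stereocentre C1' is controlled by the existing C3/C4 pair: the cis-fused chair-like transition state places the allylic C3–H, not the quaternary C2, in the plane of the alkene (minimal A(1,3) strain), so the hydroxyalkyl arm ends up anti to C2 and C1' should form as R. The step needs cyclisation to outrun direct reduction and 1,5-hydrogen transfer from the allylic C3–H; high dilution with slow stannane addition and the short ether tether that holds the alkene over the radical should secure this. The tertiary alcohol, both lactams and the benzylic ether are inert to stannyl radicals.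

Compound list
1 | 2-methyl-2-(trimethylsilyloxy)but-3-yne | C#CC(C)(C)O[Si](C)(C)C | starting material
2 | (E)-[3-methyl-3-(trimethylsilyloxy)but-1-enyl]zirconocene chloride (not isolated) | C[Si](C)(C)OC(C)(C)/C=C/[Zr](Cl)(C1C=CC=C1)C1C=CC=C1 | intermediate
3 | (E)-1-bromo-3-methyl-3-(trimethylsilyloxy)but-1-ene | C[Si](C)(C)OC(C)(C)/C=C/Br | intermediate
4 | 3-acetyl-4-hydroxy-1-methylquinolin-2(1H)-one | CC(=O)c1c(O)c2ccccc2n(C)c1=O | starting material
5 | acetone | CC(C)=O | starting material
6 | 4-hydroxy-1-methyl-3-(3-methylbut-2-enoyl)quinolin-2(1H)-one (not isolated) | CC(C)=CC(=O)c1c(O)c2ccccc2n(C)c1=O | intermediate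
7 | 2,2,6-trimethyl-2,3-dihydro-4H-pyrano[3,2-c]quinoline-4,5(6H)-dione | Cn1c(=O)c2c(c3ccccc31)OC(C)(C)CC2=O | intermediate
8 | rac-3-[(E)-3-methyl-3-(trimethylsilyloxy)but-1-enyl]-2,2,6-trimethyl-2,3-dihydro-4H-pyrano[3,2-c]quinoline-4,5(6H)-dione (not isolated) | Cn1c(=O)c2c(c3ccccc31)OC(C)(C)C(/C=C/C(C)(C)O[Si](C)(C)C)C2=O | intermediate
9 | rac-3-[(E)-3-hydroxy-3-methylbut-1-enyl]-2,2,6-trimethyl-2,3-dihydro-4H-pyrano[3,2-c]quinoline-4,5(6H)-dione | Cn1c(=O)c2c(c3ccccc31)OC(C)(C)C(/C=C/C(C)(C)O)C2=O | intermediate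
10 | (3R,4S)-4-hydroxy-3-[(E)-3-hydroxy-3-methylbut-1-enyl]-2,2,6-trimethyl-3,4-dihydro-2H-pyrano[3,2-c]quinolin-5(6H)-one (OH and alkenyl cis) | Cn1c(=O)c2c(c3ccccc31)OC(C)(C)[C@H](/C=C/C(C)(C)O)[C@@H]2O | intermediate
11 | 4-chloro-1-methylquinolin-2(1H)-one | Cn1c(=O)cc(Cl)c2ccccc12 | starting material
12 | (3R,4S)-3-[(E)-3-hydroxy-3-methylbut-1-enyl]-2,2,6-trimethyl-4-[(1-methyl-2-oxo-1,2-dihydroquinolin-4-yl)oxy]-3,4-dihydro-2H-pyrano[3,2-c]quinolin-5(6H)-one | Cn1c(=O)c2c(c3ccccc31)OC(C)(C)[C@H](/C=C/C(C)(C)O)[C@@H]2Oc1cc(=O)n(C)c2ccccc12 | intermediate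
13 | (3R,4S)-3-[(E)-3-hydroxy-3-methylbut-1-enyl]-4-[(3-iodo-1-methyl-2-oxo-1,2-dihydroquinolin-4-yl)oxy]-2,2,6-trimethyl-3,4-dihydro-2H-pyrano[3,2-c]quinolin-5(6H)-one | Cn1c(=O)c2c(c3ccccc31)OC(C)(C)[C@H](/C=C/C(C)(C)O)[C@@H]2Oc1c(I)c(=O)n(C)c2ccccc12 | intermediate
14 | CNP0202276.1: rings C and D cis-fused through C3–C4, C4 bearing the ring-D oxygen, C1' bearing CH2C(CH3)2OH anti to C2; configuration 3R, 4S, 1'R | Cn1c(=O)c2c(c3ccccc31)OC(C)(C)[C@H]1[C@@H]2Oc2c(c(=O)n(C)c3ccccc23)[C@@H]1CC(C)(C)O | target

Total step count: 7. Longest linear sequence: 6 (steps 2 to 7).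

Steps most likely to fail

Step 7 (key step). The ring-B radical may take the allylic C3–H by 1,5-hydrogen transfer or be reduced by the stannane before it cyclises, and facial control at C1' may be incomplete. The fallback sets out from 12 and returns at 14; it makes the same bond by a cationic ring closure without iodine. Catalytic Bi(OTf)3 in MeNO2/CH2Cl2 at 0 °C should ionise the tertiary allylic alcohol of 12 to an allyl cation. Its C1' terminus is then captured by the nucleophilic C3 of quinolinone B (intramolecular Friedel–Crafts allylation, six-membered ring, same A(1,3) control) to give the 2-methylprop-1-enyl pentacycle F1. Mukaiyama hydration of its trisubstituted alkene (Co(acac)2, PhSiH3, O2, THF/i-PrOH) should then give 14.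

Step 3. The pyranone enolate may open by retro-oxa-Michael reaction, coupling at the neopentyl-type enolate carbon may be slow, or the new alkene may migrate into conjugation with the ketone. The fallback sets out from 7 and returns at 9; it builds the side chain by condensation and a redox transposition. Aldol addition of the enolate of 7 (LDA, THF, −78 °C) to 3-methylbut-2-enal gives the aldol adduct F2, and dehydration (TsOH, benzene, reflux) gives the dienone F3. mCPBA (NaHCO3, CH2Cl2, 0 °C) epoxidises the distal, more electron-rich trisubstituted alkene to the epoxy enone F4. SmI2 (THF/MeOH, −78 °C) opens this vinylogous epoxy ketone reductively to a dienolate, whose kinetic alpha-protonation should give 9 with the E alkene.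

Step 4. The beta,gamma-unsaturated ketone may drift into conjugation in the amine/formate medium, or racemisation at C3 may be slower than reduction, so that stereoconvergence is incomplete. The fallback sets out from 7 and returns at 10; it sets C3 in the C–C bond formation instead. Bromination of 7 (pyridinium tribromide, THF, rt) gives the 3-bromo ketone F5. Stereoconvergent nickel-catalysed coupling of F5 with alkenylzirconocene 2, made from 1 as in step 1 (NiCl2(dme), chiral bis(oxazoline) ligand, DME/THF, 10 °C), gives the (S)-configured silyl ether ketone F6. LiBH(s-Bu)3 in THF at −78 °C should deliver hydride anti to the alkenyl group to give the cis alcohol silyl ether F7, and aqueous citric acid frees 10.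

Further compounds
F1 | step 7 | 14 with a 2-methylprop-1-enyl group on C1' in place of the 2-hydroxy-2-methylpropyl group (3R, 4S, 1'R) | Cn1c(=O)c2c(c3ccccc31)OC(C)(C)[C@H]1[C@@H]2Oc2c(c(=O)n(C)c3ccccc23)[C@@H]1C=C(C)C
F2 | step 3 | 3-(1-hydroxy-3-methylbut-2-enyl)-2,2,6-trimethyl-2,3-dihydro-4H-pyrano[3,2-c]quinoline-4,5(6H)-dione (diastereomer mixture) | Cn1c(=O)c2c(c3ccccc31)OC(C)(C)C(C(O)C=C(C)C)C2=O
F3 | step 3 | 2,2,6-trimethyl-3-(3-methylbut-2-enylidene)-2,3-dihydro-4H-pyrano[3,2-c]quinoline-4,5(6H)-dione | Cn1c(=O)c2c(c3ccccc31)OC(C)(C)C(=CC=C(C)C)C2=O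
F4 | step 3 | 3-[(3,3-dimethyloxiran-2-yl)methylidene]-2,2,6-trimethyl-2,3-dihydro-4H-pyrano[3,2-c]quinoline-4,5(6H)-dione | Cn1c(=O)c2c(c3ccccc31)OC(C)(C)C(=CC1OC1(C)C)C2=O
F5 | step 4 | rac-3-bromo-2,2,6-trimethyl-2,3-dihydro-4H-pyrano[3,2-c]quinoline-4,5(6H)-dione | Cn1c(=O)c2c(c3ccccc31)OC(C)(C)C(Br)C2=O
F6 | step 4 | (S)-3-[(E)-3-methyl-3-(trimethylsilyloxy)but-1-enyl]-2,2,6-trimethyl-2,3-dihydro-4H-pyrano[3,2-c]quinoline-4,5(6H)-dione | Cn1c(=O)c2c(c3ccccc31)OC(C)(C)[C@H](/C=C/C(C)(C)O[Si](C)(C)C)C2=O
F7 | step 4 | (3R,4S)-4-hydroxy-3-[(E)-3-methyl-3-(trimethylsilyloxy)but-1-enyl]-2,2,6-trimethyl-3,4-dihydro-2H-pyrano[3,2-c]quinolin-5(6H)-one | Cn1c(=O)c2c(c3ccccc31)OC(C)(C)[C@H](/C=C/C(C)(C)O[Si](C)(C)C)[C@@H]2O
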